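## Structural features

The target is a flavonolignan of the 2,3-dehydroisosilybin type: ring A and the pyranone ring C form a 3,5,7-trihydroxychromen-4-one, and C2 carries ring B. Ring B is also the benzo ring of a 2,3-dihydro-1,4-benzodioxine (ring D). O4', para to the C1'–C2 bond, is bonded to the benzylic carbon Ca, which bears the 4-hydroxy-3-methoxyphenyl ring E; O3' is bonded to Cb, which bears the hydroxymethyl group. Ca and Cb are the only stereocentres; they are adjacent, both R, with aryl and hydroxymethyl trans. The Ca–O4' bond is a para-oxygenated benzyl aryl ether (open to acid ionisation and hydrogenolysis), and the free flavonol oxidises easily in base and air, so free hydroxyls should appear only in the last step. The real difficulty is ring D: the two catechol oxygens must sit on the right carbons (the reverse arrangement is the silybin series) and both centres must be set absolutely. A free 1,2-diol reacting twice with an activated arene leaves that open. The C3 oxygen and the three ring A oxygens must also be in place without an oxidation at the flavone stage. The key step uses the fact that O1 (on C8a) and the oxygens on C5 and C7 are ortho, ortho and para to the C4 carbonyl. A 2,4,6-trifluorobenzoyl group has a carbonyl-activated leaving group at each of these positions, and its two ortho fluorines are equivalent.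

## Logic of the disconnections

**22 to 21.** The five O–CH2Ph bonds (on O3, O5, O7, the ring E phenol and the primary oxygen) are cut. One kind of protecting group removable under neutral reductive conditions keeps the polyphenol masked until the end. The forward step must cleave five benzyl ethers without hydrogenolysing the Ca–O4' bond or reducing C2=C3.

**21 to 19.** The C5–O and C7–O bonds are cut and replaced by C–F. Both carbons are ortho or para to the C4 carbonyl, so an O-benzyl nucleophile can replace fluoride by addition–elimination. The same fluorines are what activate ring A for the key step. The demand is that both fluorides react, the second on an already deactivated ring, without opening ring C.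

**19 to 18.** The O1–C8a bond of ring C is cut. This gives an open 1,3-dione in which the flavonol oxidation level is already present as the benzyloxy group on the central carbon. The forward closure must go through oxygen, at an ortho fluoride, and intramolecularly.

**18 to 17 (from 11) and 16.** The bond between the ring B side carbonyl carbon and the central carbon is cut. This divides the molecule into the chiral benzodioxane acid and an achiral fluorinated ketone of similar size. The forward step must be C-acylation of an enolate, not O-acylation, and the base must not attack the fluorides.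

**16 to 14 (via 15) and 13; 13 to 12.** The aryl–carbonyl bond is cut. The arene is symmetric, so deprotonation can occur at only one kind of position, and the N-methoxy-N-methylamide stops at the ketone. The aryllithium must be kept cold to avoid loss of LiF.

**11 to 10 to 9.** After the trivial ester cut, the aryl C4'–O4' bond of ring D is cut. C4' is para to the ester, so the Ca alkoxide can displace fluoride with the Ca–O bond, and hence the configuration, untouched.

- A one-pot double substitution of a free diol on a fluoro-nitro arene was rejected here. Two secondary hydroxyls of similar reactivity would compete for the first substitution. The nitro-activated ipso carbon would also allow aryl migration between the two oxygens (Smiles shift) before the second closure, so ring D regiochemistry would not be secured.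
- In 9 the carbon bearing O3' is meta to the ester and not activated, so no such migration is possible.
- The demand is that the benzylic hydroxyl be the only free one.

**9 to 7 (via 8).** The O–CH2Ph bond on the primary oxygen is cut. The forward step must distinguish the primary from the benzylic secondary hydroxyl under conditions too mild for premature ring closure.

**7 to 6 to 3 (via 5) and 4.** The acyl–nitrogen bond to the auxiliary and then the Ca–Cb bond are cut. One aldol step creates both stereocentres with O3' already on Cb. The step must be syn-selective and face-selective, since the syn relation becomes the trans relation of ring D.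

**3 to 1 and 2.** The O3'–CH2 bond is cut. This alkylation at a methylene, before any stereocentre exists, fixes which catechol oxygen ends up on Cb. It only requires that the phenoxide attack the chloromethyl carbon and not the imide carbonyl.

## Other disconnections considered

**Alternative 1:** The cut is the O4'–Ca bond of ring D. In the forward step the catechol monoether A2 (O3' already on Cb, free 4'-hydroxyl, free ring E phenol, benzylic hydroxyl of either configuration) is treated with acid. Water is lost from Ca with help from the para-hydroxyl, and the 4'-hydroxyl traps the resulting para-quinone methide to give A1 as the trans isomer.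

- In its favour: only Cb has to be set, because Ca converges under equilibrium control. On the number of controlled centres this is better than the chosen plan. Ring D regiochemistry is as secure as in the chosen plan, since O3'–Cb exists before closure. No protecting group is needed at that stage.
- Against it: the trans to cis outcome is a thermodynamic ratio, not a mechanistic certainty. Precursors of A2 usually hold Cb next to an aryl ketone, where it can epimerise. A1 needs two O-benzylations before it can enter the route at 10.
- Comparison: structurally both plans give the same ring D. Mechanistically this is a cationic closure that re-forms Ca, whereas the chosen closure is anionic and leaves both centres untouched. Step count to the benzodioxane ester is about equal. It does not address rings C and A, so it could only replace steps 1 to 5.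

**Alternative 2:** The cut removes four C–C bonds of ring A. In the forward step the diazo ketone A4, a pyranone already carrying ring B and the protected C3 oxygen, is irradiated with the silyloxyalkyne A5. Wolff shift, ketene–alkyne cycloaddition, four-electron opening of the cyclobutenone and six-electron closure should give A3.

- In its favour: four bonds form in one operation, which is better than the chosen key step in bond-forming power. The C5 and C7 oxygens arrive differentiated, which would be an advantage if they had to be told apart (they do not here). No late fluoride substitution is needed. The acetal groups come off with acid, so the Ca–O4' bond is not exposed to hydrogenolysis; on that point it is equal or better.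
- Against it: A4 is much harder to reach than 18. Ring B must be joined to the pyranone by C–C coupling, a side chain oxidised and homologated to the diazo ketone with hazardous reagents, all with the ring D stereocentres on board. The photochemistry has to work alongside several aryl ether chromophores. Two classes of protecting group are needed.
- Comparison: structurally it builds ring A from acyclic atoms, while the chosen plan only closes ring C. Mechanistically it is a pericyclic cascade against a single ionic addition–elimination. In step economy the chosen plan should be clearly shorter.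

**Alternative 3:** The cut is the O3'–Cb bond. In the forward step A7 (O4' already on Ca from opening of an epoxy alcohol at the benzylic carbon, free 3'-hydroxyl, secondary hydroxyl on Cb of the opposite configuration) is closed under Mitsunobu conditions with inversion at Cb to give A6.

- In its favour: the chirality comes from a catalytic asymmetric epoxidation, not a stoichiometric auxiliary; on that point it is better. Regiochemistry is fixed by the order of events, equal to the chosen plan. The closure is neutral.
- Against it: an epoxide next to an electron-rich arene is acid-labile and can open at Ca with partial ionisation, eroding configuration. The Mitsunobu must invert a hindered secondary carbinol where elimination and neighbouring-group participation compete. The silyl, pivaloyl and ester groups would have to be exchanged for a set that survives enolate chemistry.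
- Comparison: structurally it reaches the same ring D. Mechanistically it needs two clean inversions, while in the chosen plan neither centre undergoes substitution after the aldol. Step count for ring D is about equal, with extra protecting-group changes for the alternative.

Key step: step 10

## Route

Step 1
Reactants: 1 methyl 4-fluoro-3-hydroxybenzoate; 2 (4S)-4-benzyl-3-(chloroacetyl)-1,3-oxazolidin-2-one
Product: 3 methyl 3-{2-[(4S)-4-benzyl-2-oxo-1,3-oxazolidin-3-yl]-2-oxoethoxy}-4-fluorobenzoate
Conditions: K2CO3, MeCN, 50 °C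
Reagents that add atoms: none
Why: Williamson ether synthesis; the phenoxide displaces chloride at the activated methylene, placing O3' on the future Cb before any stereocentre exists. A phenoxide does not displace the fluoride para to the ester at this temperature.

Step 2
Reactants: 3 methyl 3-{2-[(4S)-4-benzyl-2-oxo-1,3-oxazolidin-3-yl]-2-oxoethoxy}-4-fluorobenzoate; 4 4-(benzyloxy)-3-methoxybenzaldehyde
Product: 6 methyl 3-{[(2S,3R)-1-[(4S)-4-benzyl-2-oxo-1,3-oxazolidin-3-yl]-3-[4-(benzyloxy)-3-methoxyphenyl]-3-hydroxy-1-oxopropan-2-yl]oxy}-4-fluorobenzoate, via dibutylboron Z-enolate 5 (not isolated)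
Conditions: Bu2BOTf, Et3N, CH2Cl2, −78 to 0 °C; then 4, −78 to 0 °C; pH 7 buffer, MeOH, H2O2, 0 °C
Reagents that add atoms: none
Why: Evans syn-aldol reaction of an aryloxyacetyl imide; the Z-boron enolate reacts through a closed chair transition state in which the benzyl group of the (4S)-auxiliary blocks one enolate face. This should set Cb as S and Ca as R (here C2 and C3 of the propanoyl chain), the syn relation that becomes trans in ring D.

Step 3
Reactants: 6 methyl 3-{[(2S,3R)-1-[(4S)-4-benzyl-2-oxo-1,3-oxazolidin-3-yl]-3-[4-(benzyloxy)-3-methoxyphenyl]-3-hydroxy-1-oxopropan-2-yl]oxy}-4-fluorobenzoate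
Product: 7 methyl 3-{[(1R,2R)-1-[4-(benzyloxy)-3-methoxyphenyl]-1,3-dihydroxypropan-2-yl]oxy}-4-fluorobenzoate
Conditions: NaBH4, THF/H2O (3:1), 0 °C to rt
Reagents that add atoms: none
Why: Reductive cleavage of the N-acyl oxazolidinone; borohydride attacks the activated imide carbonyl much faster than the aryl methyl ester. Neither stereocentre is touched (the descriptor at Cb changes from S to R only because the carbonyl becomes CH2OH).

Step 4
Reactants: 7 methyl 3-{[(1R,2R)-1-[4-(benzyloxy)-3-methoxyphenyl]-1,3-dihydroxypropan-2-yl]oxy}-4-fluorobenzoate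
Product: 9 methyl 3-{[(1R,2R)-3-(benzyloxy)-1-[4-(benzyloxy)-3-methoxyphenyl]-1-hydroxypropan-2-yl]oxy}-4-fluorobenzoate, via dibutylstannylene acetal 8 (not isolated)
Conditions: Bu2SnO, toluene, reflux (−H2O); then BnBr, cat. Bu4NI, 90 °C
Reagents that add atoms: benzyl bromide, BrCc1ccccc1
Why: Stannylene-acetal-mediated regioselective O-alkylation; the six-membered tin acetal of the 1,3-diol is alkylated at the less hindered primary oxygen. The medium is not basic enough to start ring closure through the primary oxygen.

Step 5
Reactants: 9 methyl 3-{[(1R,2R)-3-(benzyloxy)-1-[4-(benzyloxy)-3-methoxyphenyl]-1-hydroxypropan-2-yl]oxy}-4-fluorobenzoate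
Product: 10 methyl (2R,3R)-3-[(benzyloxy)methyl]-2-[4-(benzyloxy)-3-methoxyphenyl]-2,3-dihydro-1,4-benzodioxine-6-carboxylate
Conditions: NaH, DMF, 0 °C to rt
Reagents that add atoms: none
Why: Intramolecular SNAr; the benzylic alkoxide adds to C4', para to the ester, and fluoride leaves, closing the six-membered ring D with the Ca–O bond and both configurations retained. The carbon bearing O3' is meta to the ester, so no aryl shift between the two oxygens can scramble the regiochemistry.

Step 6
Reactants: 10 methyl (2R,3R)-3-[(benzyloxy)methyl]-2-[4-(benzyloxy)-3-methoxyphenyl]-2,3-dihydro-1,4-benzodioxine-6-carboxylate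
Product: 11 (2R,3R)-3-[(benzyloxy)methyl]-2-[4-(benzyloxy)-3-methoxyphenyl]-2,3-dihydro-1,4-benzodioxine-6-carboxylic acid
Conditions: LiOH, THF/MeOH/H2O, rt; then 1 M HCl
Reagents that add atoms: lithium hydroxide, [Li+].[OH-]
Why: Ester saponification; ring D has no acidic hydrogen next to a carbonyl, so neither epimerisation nor elimination is possible.

Step 7
Reactants: 12 (benzyloxy)acetyl chloride
Product: 13 2-(benzyloxy)-N-methoxy-N-methylacetamide
Conditions: MeNHOMe·HCl, Et3N, CH2Cl2, 0 °C to rt
Reagents that add atoms: N,O-dimethylhydroxylamine hydrochloride, CNOC.Cl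
Why: N-acylation of an amine by an acid chloride, giving the Weinreb amide.

Step 8
Reactants: 14 1,3,5-trifluorobenzene; 13 2-(benzyloxy)-N-methoxy-N-methylacetamide
Product: 16 2-(benzyloxy)-1-(2,4,6-trifluorophenyl)ethan-1-one, via (2,4,6-trifluorophenyl)lithium 15 (not isolated)
Conditions: n-BuLi, THF, −78 °C; then 13, −78 °C; aq. NH4Cl
Reagents that add atoms: none
Why: Deprotonation between two fluorines (all three ring hydrogens are equivalent) followed by Weinreb ketone synthesis; the chelated tetrahedral adduct prevents a second addition. At −78 °C the aryllithium does not lose LiF to an aryne.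

Step 9
Reactants: 11 (2R,3R)-3-[(benzyloxy)methyl]-2-[4-(benzyloxy)-3-methoxyphenyl]-2,3-dihydro-1,4-benzodioxine-6-carboxylic acid; 16 2-(benzyloxy)-1-(2,4,6-trifluorophenyl)ethan-1-one
Product: 18 2-(benzyloxy)-1-{(2R,3R)-3-[(benzyloxy)methyl]-2-[4-(benzyloxy)-3-methoxyphenyl]-2,3-dihydro-1,4-benzodioxin-6-yl}-3-(2,4,6-trifluorophenyl)propane-1,3-dione, via acid chloride 17 (not isolated)
Conditions: (COCl)2, cat. DMF, CH2Cl2, 0 °C to rt, evaporate; 16 (2 equiv), LiN(SiMe3)2 (2 equiv), THF, −78 °C; then 17, −78 to −20 °C; aq. NH4Cl
Reagents that add atoms: none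
Why: C-acylation of a ketone lithium enolate by an aroyl chloride (crossed Claisen type); the chelated enolate of the alkoxy ketone reacts at carbon, and the second equivalent of enolate takes the acidic proton of the dione. The hindered amide base and low temperature leave the fluorides alone and keep the dione from cyclising early.

Step 10
Reactants: 18 2-(benzyloxy)-1-{(2R,3R)-3-[(benzyloxy)methyl]-2-[4-(benzyloxy)-3-methoxyphenyl]-2,3-dihydro-1,4-benzodioxin-6-yl}-3-(2,4,6-trifluorophenyl)propane-1,3-dione
Product: 19 3-(benzyloxy)-2-{(2R,3R)-3-[(benzyloxy)methyl]-2-[4-(benzyloxy)-3-methoxyphenyl]-2,3-dihydro-1,4-benzodioxin-6-yl}-5,7-difluoro-4H-chromen-4-one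
Conditions: K2CO3, DMF, rt
Reagents that add atoms: none
Why: K2CO3 removes the hydrogen between the two carbonyls of 18, and the delocalised enolate can bring the oxygen of the ring B side carbonyl next to an ortho C–F carbon of the trifluorophenyl ring. Addition of that oxygen gives a Meisenheimer anion whose charge passes through C4a into the C4 carbonyl, with inductive help from the fluorines at C5 and C7; loss of fluoride then restores aromaticity with the O1–C8a bond formed (intramolecular SNAr, addition–elimination). The closest known reaction type is the base-mediated cyclisation of 1-(2-fluoroaryl)-1,3-diketones to chromones and flavones. Ring C is closed as a six-membered ring (O1, C2, C3, C4, C4a, C8a) by attack of the enolate oxygen on the aromatic carbon. No stereocentre is formed, and Ca and Cb are remote from any acidic position, so their configuration is not at risk. The step needs O- over C-arylation, ortho over para substitution and ring closure over bimolecular attack. The central carbon could reach an ortho carbon only through a four-membered ring, neither end of the enolate can reach the para carbon, and the two ortho fluorines are equivalent by symmetry, so one product should result at moderate dilution. The benzyloxy group on the central carbon becomes the protected C3 oxygen, and the fluorides left at C5 and C7 stay ortho and para to the new C4 carbonyl for step 11.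

Step 11
Reactants: 19 3-(benzyloxy)-2-{(2R,3R)-3-[(benzyloxy)methyl]-2-[4-(benzyloxy)-3-methoxyphenyl]-2,3-dihydro-1,4-benzodioxin-6-yl}-5,7-difluoro-4H-chromen-4-one
Product: 21 3,5,7-tris(benzyloxy)-2-{(2R,3R)-3-[(benzyloxy)methyl]-2-[4-(benzyloxy)-3-methoxyphenyl]-2,3-dihydro-1,4-benzodioxin-6-yl}-4H-chromen-4-one, via 7-benzyloxy-5-fluoro flavone 20 (not isolated)
Conditions: BnOH, NaH, THF, 0 °C; then 19, THF/DMF, 0 to 60 °C
Reagents that add atoms: benzyl alcohol, OCc1ccccc1
Why: Twofold SNAr by an alkoxide on a fluorinated chromone; C7 is para and C5 ortho to the C4 carbonyl. The para fluoride should go first in the polar medium, and the second substitution on the less electrophilic ring needs warming.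

Step 12
Reactants: 21 3,5,7-tris(benzyloxy)-2-{(2R,3R)-3-[(benzyloxy)methyl]-2-[4-(benzyloxy)-3-methoxyphenyl]-2,3-dihydro-1,4-benzodioxin-6-yl}-4H-chromen-4-one
Product: 22 3,5,7-trihydroxy-2-[(2R,3R)-3-(hydroxymethyl)-2-(4-hydroxy-3-methoxyphenyl)-2,3-dihydro-1,4-benzodioxin-6-yl]-4H-chromen-4-one
Conditions: H2 (1 atm), Pd/C, THF/MeOH, rt
Reagents that add atoms: none
Why: Hydrogenolysis of five benzyl ethers; the O–CH2Ph bonds are cleaved faster than the hindered cyclic Ca–O4' ether, and the pyranone C2=C3 bond is not reduced under these conditions. Ca and Cb are not affected.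

## Compound list

1 | methyl 4-fluoro-3-hydroxybenzoate | COC(=O)c1ccc(F)c(O)c1 | starting material
2 | (4S)-4-benzyl-3-(chloroacetyl)-1,3-oxazolidin-2-one | O=C(CCl)N1[C@@H](Cc2ccccc2)COC1=O | starting material
3 | methyl 3-{2-[(4S)-4-benzyl-2-oxo-1,3-oxazolidin-3-yl]-2-oxoethoxy}-4-fluorobenzoate | COC(=O)c1ccc(F)c(OCC(=O)N2[C@@H](Cc3ccccc3)COC2=O)c1 | intermediate
4 | 4-(benzyloxy)-3-methoxybenzaldehyde | COc1cc(C=O)ccc1OCc1ccccc1 | starting material
5 | dibutylboron Z-enolate of 3 | COC(=O)c1ccc(F)c(O/C=C(\OB(CCCC)CCCC)N2[C@@H](Cc3ccccc3)COC2=O)c1 | intermediate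
6 | methyl 3-{[(2S,3R)-1-[(4S)-4-benzyl-2-oxo-1,3-oxazolidin-3-yl]-3-[4-(benzyloxy)-3-methoxyphenyl]-3-hydroxy-1-oxopropan-2-yl]oxy}-4-fluorobenzoate | COC(=O)c1ccc(F)c(O[C@H](C(=O)N2[C@@H](Cc3ccccc3)COC2=O)[C@H](O)c4ccc(OCc5ccccc5)c(OC)c4)c1 | intermediate
7 | methyl 3-{[(1R,2R)-1-[4-(benzyloxy)-3-methoxyphenyl]-1,3-dihydroxypropan-2-yl]oxy}-4-fluorobenzoate | COC(=O)c1ccc(F)c(O[C@H](CO)[C@H](O)c2ccc(OCc3ccccc3)c(OC)c2)c1 | intermediate
8 | methyl 3-{[(4R,5R)-4-[4-(benzyloxy)-3-methoxyphenyl]-2,2-dibutyl-1,3,2-dioxastanninan-5-yl]oxy}-4-fluorobenzoate | CCCC[Sn]1(CCCC)OC[C@@H](Oc2cc(C(=O)OC)ccc2F)[C@@H](c2ccc(OCc3ccccc3)c(OC)c2)O1 | intermediate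
9 | methyl 3-{[(1R,2R)-3-(benzyloxy)-1-[4-(benzyloxy)-3-methoxyphenyl]-1-hydroxypropan-2-yl]oxy}-4-fluorobenzoate | COC(=O)c1ccc(F)c(O[C@H](COCc2ccccc2)[C@H](O)c2ccc(OCc3ccccc3)c(OC)c2)c1 | intermediate
10 | methyl (2R,3R)-3-[(benzyloxy)methyl]-2-[4-(benzyloxy)-3-methoxyphenyl]-2,3-dihydro-1,4-benzodioxine-6-carboxylate | COc1cc([C@H]2Oc3ccc(C(=O)OC)cc3O[C@@H]2COCc4ccccc4)ccc1OCc5ccccc5 | intermediate
11 | (2R,3R)-3-[(benzyloxy)methyl]-2-[4-(benzyloxy)-3-methoxyphenyl]-2,3-dihydro-1,4-benzodioxine-6-carboxylic acid | COc1cc([C@H]2Oc3ccc(C(=O)O)cc3O[C@@H]2COCc4ccccc4)ccc1OCc5ccccc5 | intermediate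
12 | (benzyloxy)acetyl chloride | O=C(Cl)COCc1ccccc1 | starting material
13 | 2-(benzyloxy)-N-methoxy-N-methylacetamide | CON(C)C(=O)COCc1ccccc1 | intermediate
14 | 1,3,5-trifluorobenzene | Fc1cc(F)cc(F)c1 | starting material
15 | (2,4,6-trifluorophenyl)lithium | [Li]c1c(F)cc(F)cc1F | intermediate
16 | 2-(benzyloxy)-1-(2,4,6-trifluorophenyl)ethan-1-one | O=C(COCc1ccccc1)c1c(F)cc(F)cc1F | intermediate
17 | (2R,3R)-3-[(benzyloxy)methyl]-2-[4-(benzyloxy)-3-methoxyphenyl]-2,3-dihydro-1,4-benzodioxine-6-carbonyl chloride | COc1cc([C@H]2Oc3ccc(C(=O)Cl)cc3O[C@@H]2COCc4ccccc4)ccc1OCc5ccccc5 | intermediate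
18 | 2-(benzyloxy)-1-{(2R,3R)-3-[(benzyloxy)methyl]-2-[4-(benzyloxy)-3-methoxyphenyl]-2,3-dihydro-1,4-benzodioxin-6-yl}-3-(2,4,6-trifluorophenyl)propane-1,3-dione | COc1cc([C@H]2Oc3ccc(C(=O)C(OCc4ccccc4)C(=O)c5c(F)cc(F)cc5F)cc3O[C@@H]2COCc6ccccc6)ccc1OCc7ccccc7 | intermediate
19 | 3-(benzyloxy)-2-{(2R,3R)-3-[(benzyloxy)methyl]-2-[4-(benzyloxy)-3-methoxyphenyl]-2,3-dihydro-1,4-benzodioxin-6-yl}-5,7-difluoro-4H-chromen-4-one | COc1cc([C@H]2Oc3ccc(-c4oc5cc(F)cc(F)c5c(=O)c4OCc6ccccc6)cc3O[C@@H]2COCc7ccccc7)ccc1OCc8ccccc8 | intermediate
20 | 3,7-bis(benzyloxy)-2-{(2R,3R)-3-[(benzyloxy)methyl]-2-[4-(benzyloxy)-3-methoxyphenyl]-2,3-dihydro-1,4-benzodioxin-6-yl}-5-fluoro-4H-chromen-4-one | COc1cc([C@H]2Oc3ccc(-c4oc5cc(OCc6ccccc6)cc(F)c5c(=O)c4OCc6ccccc6)cc3O[C@@H]2COCc7ccccc7)ccc1OCc8ccccc8 | intermediate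
21 | 3,5,7-tris(benzyloxy)-2-{(2R,3R)-3-[(benzyloxy)methyl]-2-[4-(benzyloxy)-3-methoxyphenyl]-2,3-dihydro-1,4-benzodioxin-6-yl}-4H-chromen-4-one | COc1cc([C@H]2Oc3ccc(-c4oc5cc(OCc6ccccc6)cc(OCc6ccccc6)c5c(=O)c4OCc6ccccc6)cc3O[C@@H]2COCc7ccccc7)ccc1OCc8ccccc8 | intermediate
22 | 3,5,7-trihydroxy-2-[(2R,3R)-3-(hydroxymethyl)-2-(4-hydroxy-3-methoxyphenyl)-2,3-dihydro-1,4-benzodioxin-6-yl]-4H-chromen-4-one | COc1cc([C@H]2Oc3ccc(-c4oc5cc(O)cc(O)c5c(=O)c4O)cc3O[C@@H]2CO)ccc1O | target

## Step count and least certain steps

Total: 12 steps. Longest linear sequence: 10 steps (steps 1 to 6 and 9 to 12); steps 7 and 8 form the short branch.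

**Step 10 (key step).** The most likely failures are attack of the enolate of one molecule on the para fluorine of another if the twisted 2,6-difluorobenzoyl group reaches the reactive conformation slowly, cleavage of the dione by adventitious hydroxide (retro-Claisen), and amination of the activated fluorides by dimethylamine from DMF if heating is needed.

The fallback closes ring C at O1–C2 by condensation with the ring A oxygens already in place. It sets out from 11 (through 17) and comes back at 21, bypassing 18 to 20. Hoesch acylation of benzene-1,3,5-triol with (benzyloxy)acetonitrile (ZnCl2, HCl, Et2O; then hot water) should give 2-(benzyloxy)-1-(2,4,6-trihydroxyphenyl)ethan-1-one F1. Twofold benzylation (BnBr, K2CO3, DMF), which leaves the chelated hydroxyl free, should give 2-(benzyloxy)-1-[2,4-bis(benzyloxy)-6-hydroxyphenyl]ethan-1-one F2. Esterification of F2 with 17 (pyridine, cat. DMAP) should give the aryl ester F3. Baker–Venkataraman acyl shift (LiN(SiMe3)2, THF, −20 °C) should give the phenolic 1,3-dione F4. Cyclodehydration (AcOH, NaOAc, 100 °C) should then give 21.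

**Step 9.** O-acylation of the ambident enolate to an enol ester, or a second acylation of the product enolate, may compete because the acid chloride is hard and the enolate hindered by the benzyloxy group.

The fallback replaces acylation by aldol addition and oxidation, where only carbon can react. It sets out from 10 and 16 and comes back at 18. Reduction of 10 (LiAlH4, THF, 0 °C) should give the benzylic alcohol {(2R,3R)-3-[(benzyloxy)methyl]-2-[4-(benzyloxy)-3-methoxyphenyl]-2,3-dihydro-1,4-benzodioxin-6-yl}methanol F5. Oxidation (MnO2, CH2Cl2) should give the aldehyde (2R,3R)-3-[(benzyloxy)methyl]-2-[4-(benzyloxy)-3-methoxyphenyl]-2,3-dihydro-1,4-benzodioxine-6-carbaldehyde F6. Addition of the lithium enolate of 16 at −78 °C with a cold quench should give the hydroxy ketone 2-(benzyloxy)-3-{(2R,3R)-3-[(benzyloxy)methyl]-2-[4-(benzyloxy)-3-methoxyphenyl]-2,3-dihydro-1,4-benzodioxin-6-yl}-3-hydroxy-1-(2,4,6-trifluorophenyl)propan-1-one F7 as a mixture at the two new centres. Dess–Martin oxidation should give 18.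

**Step 11.** The second substitution may stall, because the first alkoxy group makes ring A less electrophilic, and reversible addition of the alkoxide at C2 can open ring C and lead to degradation on prolonged heating.

The fallback keeps the same ring C closure but installs the ring A oxygens on the arene first. It sets out from 14 (with 13 and 17) and comes back at 21. Twofold substitution of 14 (NaOCH2Ph, N-methylpyrrolidone, 100 °C) should give 1,3-bis(benzyloxy)-5-fluorobenzene F8. Bromination (N-bromosuccinimide, MeCN, 0 °C) at the position between fluorine and a benzyloxy group should give 1,5-bis(benzyloxy)-2-bromo-3-fluorobenzene F9. Bromine–lithium exchange (n-BuLi, THF, −78 °C) and addition to 13 should give 2-(benzyloxy)-1-[2,4-bis(benzyloxy)-6-fluorophenyl]ethan-1-one F10. Acylation of its lithium enolate with 17 as in step 9 should give the dione F11. Closure of the O1–C8a bond by SNAr (Cs2CO3, DMF, 80 °C) should give 21.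

**Step 4.** Alkylation may occur at the benzylic oxygen or twice, and the tin alkoxide may exchange with the methyl ester at 90 °C. The selectivity rests only on the steric difference between the two oxygens of the tin acetal.

The fallback uses a protecting group that reacts only with primary hydroxyls and cannot migrate. It sets out from 7 and comes back at 10. Tritylation (Ph3CCl, Et3N, cat. DMAP, CH2Cl2) should give methyl 3-{[(1R,2R)-1-[4-(benzyloxy)-3-methoxyphenyl]-1-hydroxy-3-(trityloxy)propan-2-yl]oxy}-4-fluorobenzoate F12. Ring closure as in step 5 (NaH, DMF) should give the trityl ether F13. Mild acid (80% AcOH, 40 °C) should give methyl (2R,3R)-2-[4-(benzyloxy)-3-methoxyphenyl]-3-(hydroxymethyl)-2,3-dihydro-1,4-benzodioxine-6-carboxylate F14. Benzylation (NaH, BnBr, THF) should give 10.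

## Further compounds

F1 | step 10 | 2-(benzyloxy)-1-(2,4,6-trihydroxyphenyl)ethan-1-one | O=C(COCc1ccccc1)c1c(O)cc(O)cc1O
F2 | step 10 | 2-(benzyloxy)-1-[2,4-bis(benzyloxy)-6-hydroxyphenyl]ethan-1-one | O=C(COCc1ccccc1)c1c(O)cc(OCc2ccccc2)cc1OCc1ccccc1
F3 | step 10 | 3,5-bis(benzyloxy)-2-[(benzyloxy)acetyl]phenyl (2R,3R)-3-[(benzyloxy)methyl]-2-[4-(benzyloxy)-3-methoxyphenyl]-2,3-dihydro-1,4-benzodioxine-6-carboxylate | COc1cc([C@H]2Oc3ccc(C(=O)Oc4cc(OCc5ccccc5)cc(OCc5ccccc5)c4C(=O)COCc4ccccc4)cc3O[C@@H]2COCc6ccccc6)ccc1OCc7ccccc7
F4 | step 10 | 2-(benzyloxy)-1-[2,4-bis(benzyloxy)-6-hydroxyphenyl]-3-{(2R,3R)-3-[(benzyloxy)methyl]-2-[4-(benzyloxy)-3-methoxyphenyl]-2,3-dihydro-1,4-benzodioxin-6-yl}propane-1,3-dione | COc1cc([C@H]2Oc3ccc(C(=O)C(OCc4ccccc4)C(=O)c4c(O)cc(OCc5ccccc5)cc4OCc4ccccc4)cc3O[C@@H]2COCc6ccccc6)ccc1OCc7ccccc7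
F5 | step 9 | {(2R,3R)-3-[(benzyloxy)methyl]-2-[4-(benzyloxy)-3-methoxyphenyl]-2,3-dihydro-1,4-benzodioxin-6-yl}methanol | COc1cc([C@H]2Oc3ccc(CO)cc3O[C@@H]2COCc4ccccc4)ccc1OCc5ccccc5
F6 | step 9 | (2R,3R)-3-[(benzyloxy)methyl]-2-[4-(benzyloxy)-3-methoxyphenyl]-2,3-dihydro-1,4-benzodioxine-6-carbaldehyde | COc1cc([C@H]2Oc3ccc(C=O)cc3O[C@@H]2COCc4ccccc4)ccc1OCc5ccccc5
F7 | step 9 | 2-(benzyloxy)-3-{(2R,3R)-3-[(benzyloxy)methyl]-2-[4-(benzyloxy)-3-methoxyphenyl]-2,3-dihydro-1,4-benzodioxin-6-yl}-3-hydroxy-1-(2,4,6-trifluorophenyl)propan-1-one | COc1cc([C@H]2Oc3ccc(C(O)C(OCc4ccccc4)C(=O)c5c(F)cc(F)cc5F)cc3O[C@@H]2COCc6ccccc6)ccc1OCc7ccccc7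
F8 | step 11 | 1,3-bis(benzyloxy)-5-fluorobenzene | Fc1cc(OCc2ccccc2)cc(OCc2ccccc2)c1
F9 | step 11 | 1,5-bis(benzyloxy)-2-bromo-3-fluorobenzene | Fc1cc(OCc2ccccc2)cc(OCc2ccccc2)c1Br
F10 | step 11 | 2-(benzyloxy)-1-[2,4-bis(benzyloxy)-6-fluorophenyl]ethan-1-one | O=C(COCc1ccccc1)c1c(F)cc(OCc2ccccc2)cc1OCc1ccccc1
F11 | step 11 | 2-(benzyloxy)-1-[2,4-bis(benzyloxy)-6-fluorophenyl]-3-{(2R,3R)-3-[(benzyloxy)methyl]-2-[4-(benzyloxy)-3-methoxyphenyl]-2,3-dihydro-1,4-benzodioxin-6-yl}propane-1,3-dione | COc1cc([C@H]2Oc3ccc(C(=O)C(OCc4ccccc4)C(=O)c4c(F)cc(OCc5ccccc5)cc4OCc4ccccc4)cc3O[C@@H]2COCc6ccccc6)ccc1OCc7ccccc7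
F12 | step 4 | methyl 3-{[(1R,2R)-1-[4-(benzyloxy)-3-methoxyphenyl]-1-hydroxy-3-(trityloxy)propan-2-yl]oxy}-4-fluorobenzoate | COC(=O)c1ccc(F)c(O[C@H](COC(c2ccccc2)(c2ccccc2)c2ccccc2)[C@H](O)c2ccc(OCc3ccccc3)c(OC)c2)c1
F13 | step 4 | methyl (2R,3R)-2-[4-(benzyloxy)-3-methoxyphenyl]-3-[(trityloxy)methyl]-2,3-dihydro-1,4-benzodioxine-6-carboxylate | COc1cc([C@H]2Oc3ccc(C(=O)OC)cc3O[C@@H]2COC(c4ccccc4)(c4ccccc4)c4ccccc4)ccc1OCc5ccccc5
F14 | step 4 | methyl (2R,3R)-2-[4-(benzyloxy)-3-methoxyphenyl]-3-(hydroxymethyl)-2,3-dihydro-1,4-benzodioxine-6-carboxylate | COc1cc([C@H]2Oc3ccc(C(=O)OC)cc3O[C@@H]2CO)ccc1OCc4ccccc4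
A1 | alternative 1 | methyl (2R,3R)-2-(4-hydroxy-3-methoxyphenyl)-3-(hydroxymethyl)-2,3-dihydro-1,4-benzodioxine-6-carboxylate | COc1cc([C@H]2Oc3ccc(C(=O)OC)cc3O[C@@H]2CO)ccc1O
A2 | alternative 1 | methyl 3-{[(2R)-1,3-dihydroxy-1-(4-hydroxy-3-methoxyphenyl)propan-2-yl]oxy}-4-hydroxybenzoate (configuration at C1 open) | COC(=O)c1ccc(O)c(O[C@H](CO)C(O)c2ccc(O)c(OC)c2)c1
A3 | alternative 2 | 5-hydroxy-3-(methoxymethoxy)-2-{(2R,3R)-3-[(methoxymethoxy)methyl]-2-[3-methoxy-4-(methoxymethoxy)phenyl]-2,3-dihydro-1,4-benzodioxin-6-yl}-7-[(triisopropylsilyl)oxy]-4H-chromen-4-one | COc1cc([C@H]2Oc3ccc(-c4oc5cc(O[Si](C(C)C)(C(C)C)C(C)C)cc(O)c5c(=O)c4OCOC)cc3O[C@@H]2COCOC)ccc1OCOC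
A4 | alternative 2 | 6-(diazoacetyl)-3-(methoxymethoxy)-2-{(2R,3R)-3-[(methoxymethoxy)methyl]-2-[3-methoxy-4-(methoxymethoxy)phenyl]-2,3-dihydro-1,4-benzodioxin-6-yl}-4H-pyran-4-one | COc1cc([C@H]2Oc3ccc(-c4oc(C(=O)C=[N+]=[N-])cc(=O)c4OCOC)cc3O[C@@H]2COCOC)ccc1OCOC
A5 | alternative 2 | (ethynyloxy)triisopropylsilane | C#CO[Si](C(C)C)(C(C)C)C(C)C
A6 | alternative 3 | methyl (2R,3R)-3-{[(tert-butyldimethylsilyl)oxy]methyl}-2-[3-methoxy-4-(pivaloyloxy)phenyl]-2,3-dihydro-1,4-benzodioxine-6-carboxylate | COc1cc([C@H]2Oc3ccc(C(=O)OC)cc3O[C@@H]2CO[Si](C)(C)C(C)(C)C)ccc1OC(=O)C(C)(C)C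
A7 | alternative 3 | methyl 4-{[(1R,2S)-3-[(tert-butyldimethylsilyl)oxy]-2-hydroxy-1-[3-methoxy-4-(pivaloyloxy)phenyl]propyl]oxy}-3-hydroxybenzoate | COC(=O)c1ccc(O[C@@H]([C@@H](O)CO[Si](C)(C)C(C)(C)C)c2ccc(OC(=O)C(C)(C)C)c(OC)c2)c(O)c1
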